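The decalin is unravelled to a linear polyene that carries all twenty carbons (drimane locants). Everything rests on closing ring A at the C4–C5 bond: a configurationally defined chloronium ion bridging C3/C4, released from an anti-chlorohydrin triflate, is opened at the quaternary C4 by the (E)-C5=C10 olefin while C9 of a γ-silyl enoate closes ring B. The step exploits the antiperiplanar relation between the equatorial C3–Cl bond and the C4–C5 bond of ring A (axial methyl, equatorial side chain at C4). One operation forms C4–C5 and C9–C10 and sets C3, C4, C5, C9 and C10, with the C1 silyl ether as matched control element. The precursor is an acyclic chlorohydrin grown from (E)-geranylacetone.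

Key step: step 11

Remark: the pure (E)-isomer of geranylacetone is assumed to be purchasable. Ring locants C1–C12 are those of the drimane skeleton of the target (ring A: C1–C5 and C10; ring B: C5–C10; C11 on C9; C12 on C8); α is the face opposite the C10 methyl group. Open-chain compounds carry ordinary chain locants.

Step 1
Reactants: 1 (E)-geranylacetone
Product: 3 (3S,5E)-3-hydroxy-6,10-dimethylundeca-5,9-dien-2-one, via anilinooxy ketone 2 (not isolated)
Conditions: 1 (3 equiv, excess recovered), PhNO (slow addition), D-proline (20 mol%), DMSO, rt; then CuSO4·5H2O (30 mol%), MeOH, 0 °C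
Reagents that add atoms: nitrosobenzene O=Nc1ccccc1
Why: Proline enamine catalysis (organocatalytic α-aminoxylation, O-selective nitroso aldol) should engage the more substituted enamine at C3 and deliver oxygen to one enamine face through the hydrogen-bonded carboxylic acid transition state, D-proline giving the (S)-centre (the future C1), after which copper-mediated N–O cleavage frees the alcohol without touching ketone or olefins.

Step 2
Reactants: 3 (3S,5E)-3-hydroxy-6,10-dimethylundeca-5,9-dien-2-one
Product: 4 (3S)-3-hydroxy-4-[(2R,3R)-3-methyl-3-(4-methylpent-3-en-1-yl)oxiran-2-yl]butan-2-one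
Conditions: VO(acac)2 (5 mol%), t-BuOOH (1.5 equiv), CH2Cl2, 0 °C to rt
Reagents that add atoms: tert-butyl hydroperoxide CC(C)(C)OO
Why: Hydroxyl-directed vanadium-catalysed epoxidation should reach only the homoallylic 5,6-olefin (the remote 9,10-olefin is not delivered to), and the chair-like vanadate transition state with the acetyl group equatorial and the alkene turned outward to avoid A(1,3) strain with the (Z)-methyl group should give the 1,3-syn (R,R)-epoxide, which fixes the future C3/C4 configuration.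

Step 3
Reactants: 4 (3S)-3-hydroxy-4-[(2R,3R)-3-methyl-3-(4-methylpent-3-en-1-yl)oxiran-2-yl]butan-2-one
Product: 5 (3S)-3-[(tert-butyldimethylsilyl)oxy]-4-[(2R,3R)-3-methyl-3-(4-methylpent-3-en-1-yl)oxiran-2-yl]butan-2-one
Conditions: TBSCl, imidazole, DMF, rt
Reagents that add atoms: tert-butyldimethylsilyl chloride CC(C)(C)[Si](C)(C)Cl
Why: Silyl ether formation on the only hydroxyl group masks the future C1 oxygen as a bulky, weakly nucleophilic ether meant to survive to the last step; no stereocentre is touched.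

Step 4
Reactants: 5 (3S)-3-[(tert-butyldimethylsilyl)oxy]-4-[(2R,3R)-3-methyl-3-(4-methylpent-3-en-1-yl)oxiran-2-yl]butan-2-one; 6 triethyl phosphonoacetate
Product: 7 ethyl (2E,4S)-4-[(tert-butyldimethylsilyl)oxy]-3-methyl-5-[(2R,3R)-3-methyl-3-(4-methylpent-3-en-1-yl)oxiran-2-yl]pent-2-enoate
Conditions: NaH, THF, 0 to 40 °C
Reagents that add atoms: none
Why: Horner–Wadsworth–Emmons olefination of the α-silyloxy methyl ketone should give the (E)-trisubstituted enoate (ester trans to the branched silyloxy carbon), which is the future (E)-C5=C10 olefin, and the weakly basic phosphonate anion should not epimerise the α-centre.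

Step 5
Reactants: 7 ethyl (2E,4S)-4-[(tert-butyldimethylsilyl)oxy]-3-methyl-5-[(2R,3R)-3-methyl-3-(4-methylpent-3-en-1-yl)oxiran-2-yl]pent-2-enoate
Product: 8 (2E,4S)-4-[(tert-butyldimethylsilyl)oxy]-3-methyl-5-[(2R,3R)-3-methyl-3-(4-methylpent-3-en-1-yl)oxiran-2-yl]pent-2-en-1-ol
Conditions: i-Bu2AlH (2.2 equiv), CH2Cl2, −78 °C
Reagents that add atoms: none
Why: 1,2-Reduction of the enoate with i-Bu2AlH at low temperature should give the allylic alcohol and leave the trisubstituted epoxide and the silyl ether untouched.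

Step 6
Reactants: 8 (2E,4S)-4-[(tert-butyldimethylsilyl)oxy]-3-methyl-5-[(2R,3R)-3-methyl-3-(4-methylpent-3-en-1-yl)oxiran-2-yl]pent-2-en-1-ol
Product: 9 (2E,4S)-1-bromo-4-[(tert-butyldimethylsilyl)oxy]-3-methyl-5-[(2R,3R)-3-methyl-3-(4-methylpent-3-en-1-yl)oxiran-2-yl]pent-2-ene
Conditions: CBr4, PPh3, 2,6-lutidine, CH2Cl2, −20 °C
Reagents that add atoms: tetrabromomethane BrC(Br)(Br)Br
Why: Appel bromination should convert the primary allylic alcohol into the bromide by SN2 at the unhindered carbon, without allylic transposition and under neutral conditions that spare the epoxide.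

Step 7
Reactants: 9 (2E,4S)-1-bromo-4-[(tert-butyldimethylsilyl)oxy]-3-methyl-5-[(2R,3R)-3-methyl-3-(4-methylpent-3-en-1-yl)oxiran-2-yl]pent-2-ene; 10 methyl acetoacetate
Product: 11 methyl (6E,8S)-8-[(tert-butyldimethylsilyl)oxy]-7-methyl-9-[(2R,3R)-3-methyl-3-(4-methylpent-3-en-1-yl)oxiran-2-yl]-3-oxonon-6-enoate
Conditions: 10, NaH then n-BuLi, THF, 0 °C; then 9, 0 °C
Reagents that add atoms: none
Why: γ-Alkylation of the acetoacetate dianion (the more reactive terminal carbanion attacks the allylic bromide by SN2) should append C7, C8, C9 and C11 as a β-keto ester.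

Step 8
Reactants: 11 methyl (6E,8S)-8-[(tert-butyldimethylsilyl)oxy]-7-methyl-9-[(2R,3R)-3-methyl-3-(4-methylpent-3-en-1-yl)oxiran-2-yl]-3-oxonon-6-enoate
Product: 12 methyl (2Z,6E,8S)-8-[(tert-butyldimethylsilyl)oxy]-3-[(diethoxyphosphoryl)oxy]-7-methyl-9-[(2R,3R)-3-methyl-3-(4-methylpent-3-en-1-yl)oxiran-2-yl]nona-2,6-dienoate
Conditions: NaH, ClP(O)(OEt)2, Et2O, 0 °C
Reagents that add atoms: diethyl chlorophosphate CCOP(=O)(Cl)OCC
Why: O-Phosphorylation of the chelated sodium enolate of the β-keto ester should give the (Z)-enol phosphate, which fixes the future C8=C9 geometry (ester trans to C7).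

Step 9
Reactants: 12 methyl (2Z,6E,8S)-8-[(tert-butyldimethylsilyl)oxy]-3-[(diethoxyphosphoryl)oxy]-7-methyl-9-[(2R,3R)-3-methyl-3-(4-methylpent-3-en-1-yl)oxiran-2-yl]nona-2,6-dienoate; 13 (trimethylsilyl)methylmagnesium chloride
Product: 14 methyl (2Z,6E,8S)-8-[(tert-butyldimethylsilyl)oxy]-7-methyl-9-[(2R,3R)-3-methyl-3-(4-methylpent-3-en-1-yl)oxiran-2-yl]-3-[(trimethylsilyl)methyl]nona-2,6-dienoate
Conditions: Ni(acac)2 (5 mol%), THF, rt
Reagents that add atoms: none
Why: Nickel-catalysed Kumada-type cross-coupling of the enol phosphate with Grignard reagent 13 should proceed with retention of olefin geometry and install C12 as an allylsilane (γ-silyl enoate), the terminator for ring B.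

Step 10
Reactants: 14 methyl (2Z,6E,8S)-8-[(tert-butyldimethylsilyl)oxy]-7-methyl-9-[(2R,3R)-3-methyl-3-(4-methylpent-3-en-1-yl)oxiran-2-yl]-3-[(trimethylsilyl)methyl]nona-2,6-dienoate
Product: 15 methyl (2Z,6E,8S,10R,11S)-8-[(tert-butyldimethylsilyl)oxy]-11-chloro-10-hydroxy-7,11,15-trimethyl-3-[(trimethylsilyl)methyl]hexadeca-2,6,14-trienoate
Conditions: HCl (1 M in Et2O, 1.2 equiv), CH2Cl2, −78 °C
Reagents that add atoms: hydrogen chloride Cl
Why: Acid-mediated epoxide opening by chloride should occur at the tertiary carbon with inversion (borderline SN2) to give the anti-chlorohydrin, while the electron-poor γ-silyl enoate should resist protodesilylation at this temperature; the regioisomer from attack at the secondary carbon would be an equally competent precursor, because both ionise to the same chloronium ion.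

Step 11
Reactants: 15 methyl (2Z,6E,8S,10R,11S)-8-[(tert-butyldimethylsilyl)oxy]-11-chloro-10-hydroxy-7,11,15-trimethyl-3-[(trimethylsilyl)methyl]hexadeca-2,6,14-trienoate
Product: 18 methyl 1α-[(tert-butyldimethylsilyl)oxy]-3β-chloro-4β,10β-dimethyl-4α-(4-methylpent-3-en-1-yl)-8-methylene-trans-decalin-9β-carboxylate, via triflate 16 (not isolated), via chloronium triflate 17 (not isolated)
Conditions: Tf2O (1.1 equiv), 2,6-di-tert-butyl-4-methylpyridine, CH2Cl2, −78 °C; then (CF3)2CHOH, −78 to 0 °C
Reagents that add atoms: none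
Why: The carbinol of 15 (the future C3) is triflated and ionises with rear-side participation of the neighbouring tertiary chlorine, so that chloronium ion 17 forms only across C3/C4 and on the face opposite to the former epoxide; the (E)-C5=C10 π bond then opens it at the tertiary C4 with inversion, and C9 of the γ-silyl enoate captures the developing C10 cation with loss of Me3Si+ (anti SE2′), leaving the C8 exo-methylene. The closest known reaction types are the solvolytic generation of configurationally stable chloronium ions from β-chloro sulfonates and halonium-initiated, allylsilane-terminated polyene cyclisations. Ring A closes 6-endo at the chloronium ion (Markovnikov attack on C4, C5=C10 endocyclic) and ring B closes 6-endo-trig onto C10, both through chair transition states. C3 and C4 derive stereospecifically from the epoxide (one inversion at C3, two at C4), C5 and C10 from anti addition across the (E)-olefin (trans fusion, axial C10 methyl) and C9 from the (Z)-enoate geometry (equatorial ester), while the C1 stereocentre is matched to the chloronium configuration so that its silyloxy group sits axial in the chair, away from the peri position next to the C9 ester. The step needs the inductively weakened C5=C10 olefin to outrun capture of the chloronium ion by the C1 ether oxygen and E1 loss, which the bulky silyl group, the buffered non-nucleophilic medium and the chair pre-organisation are meant to secure, while the side-chain olefin could engage the ion only through a disfavoured 5-endo closure at the less electrophilic C3.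

Step 12
Reactants: 18 methyl 1α-[(tert-butyldimethylsilyl)oxy]-3β-chloro-4β,10β-dimethyl-4α-(4-methylpent-3-en-1-yl)-8-methylene-trans-decalin-9β-carboxylate
Product: 19 [1α-[(tert-butyldimethylsilyl)oxy]-3β-chloro-4β,10β-dimethyl-4α-(4-methylpent-3-en-1-yl)-8-methylene-trans-decalin-9β-yl]methanol
Conditions: i-Bu2AlH (2.5 equiv), CH2Cl2, −78 to 0 °C
Reagents that add atoms: none
Why: Reduction of the hindered β,γ-unsaturated ester with i-Bu2AlH should give the C11 alcohol without migration of the exocyclic olefin, and the equatorial neopentyl chloride should be inert to the hydride.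

Step 13
Reactants: 19 [1α-[(tert-butyldimethylsilyl)oxy]-3β-chloro-4β,10β-dimethyl-4α-(4-methylpent-3-en-1-yl)-8-methylene-trans-decalin-9β-yl]methanol
Product: 20 8α,12-epoxide of 19 (spiro-oxirane at C8 with oxygen on the α face)
Conditions: VO(acac)2 (5 mol%), t-BuOOH (1.5 equiv), CH2Cl2, rt
Reagents that add atoms: tert-butyl hydroperoxide CC(C)(C)OO
Why: Hydroxyl-directed vanadium-catalysed epoxidation should deliver oxygen only to the homoallylic exocyclic C8=C12 olefin, from the α face away from the C10 methyl group, the trisubstituted side-chain olefin being out of reach of the vanadate; the configuration of the spiro centre is of no consequence, because C8 becomes trigonal in the next step.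

Step 14
Reactants: 20 8α,12-epoxide of 19
Product: 21 1α-[(tert-butyldimethylsilyl)oxy]-3β-chloro-4β,10β-dimethyl-4α-(4-methylpent-3-en-1-yl)-trans-decal-7-ene-8,9β-dimethanol
Conditions: Al(Oi-Pr)3, toluene, 110 °C
Reagents that add atoms: none
Why: Aluminium alkoxide-mediated epoxide-to-allylic-alcohol isomerisation (syn β-elimination within the aluminium-bound epoxide) should remove the accessible C7 hydrogen rather than the hindered C9 hydrogen and give the C7=C8 olefin with C12 as a primary allylic alcohol; the equatorial chloride has no antiperiplanar hydrogen for E2.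

Step 15
Reactants: 21 1α-[(tert-butyldimethylsilyl)oxy]-3β-chloro-4β,10β-dimethyl-4α-(4-methylpent-3-en-1-yl)-trans-decal-7-ene-8,9β-dimethanol
Product: 22 1α-[(tert-butyldimethylsilyl)oxy]-3β-chloro-4β,10β-dimethyl-4α-(4-methylpent-3-en-1-yl)-trans-decal-7-ene-8,9β-dicarbaldehyde
Conditions: (COCl)2, DMSO, CH2Cl2, −78 °C; then i-Pr2NEt, −78 to −40 °C
Reagents that add atoms: none
Why: Swern oxidation should convert both primary alcohols at once at low temperature, before a lactol can form, and the hindered base with a cold quench should keep the equatorial C9 formyl group from epimerising.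

Step 16
Reactants: 22 1α-[(tert-butyldimethylsilyl)oxy]-3β-chloro-4β,10β-dimethyl-4α-(4-methylpent-3-en-1-yl)-trans-decal-7-ene-8,9β-dicarbaldehyde
Product: 23 (1S,3S,4S,5R,9R,10S)-3β-chloro-1α-hydroxy-4β,10β-dimethyl-4α-(4-methylpent-3-en-1-yl)-trans-decal-7-ene-8,9β-dicarbaldehyde
Conditions: HF·pyridine, pyridine, THF, 0 °C to rt
Reagents that add atoms: none
Why: Fluoride-mediated desilylation under buffered, non-basic conditions should release the axial C1 hydroxyl group without enolising the C9 aldehyde or adding to the enal.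

Compound list
1 | (E)-geranylacetone, (5E)-6,10-dimethylundeca-5,9-dien-2-one | CC(=O)CC/C=C(\C)CCC=C(C)C | starting material
2 | (3S,5E)-3-(anilinooxy)-6,10-dimethylundeca-5,9-dien-2-one | CC(=O)[C@@H](ONc1ccccc1)C/C=C(\C)CCC=C(C)C | intermediate
3 | (3S,5E)-3-hydroxy-6,10-dimethylundeca-5,9-dien-2-one | CC(=O)[C@@H](O)C/C=C(\C)CCC=C(C)C | intermediate
4 | (3S)-3-hydroxy-4-[(2R,3R)-3-methyl-3-(4-methylpent-3-en-1-yl)oxiran-2-yl]butan-2-one | CC(=O)[C@@H](O)C[C@H]1O[C@]1(C)CCC=C(C)C | intermediate
5 | (3S)-3-[(tert-butyldimethylsilyl)oxy]-4-[(2R,3R)-3-methyl-3-(4-methylpent-3-en-1-yl)oxiran-2-yl]butan-2-one | CC(=O)[C@@H](O[Si](C)(C)C(C)(C)C)C[C@H]1O[C@]1(C)CCC=C(C)C | intermediate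
6 | triethyl phosphonoacetate | CCOC(=O)CP(=O)(OCC)OCC | starting material
7 | ethyl (2E,4S)-4-[(tert-butyldimethylsilyl)oxy]-3-methyl-5-[(2R,3R)-3-methyl-3-(4-methylpent-3-en-1-yl)oxiran-2-yl]pent-2-enoate | CCOC(=O)/C=C(\C)[C@@H](O[Si](C)(C)C(C)(C)C)C[C@H]1O[C@]1(C)CCC=C(C)C | intermediate
8 | (2E,4S)-4-[(tert-butyldimethylsilyl)oxy]-3-methyl-5-[(2R,3R)-3-methyl-3-(4-methylpent-3-en-1-yl)oxiran-2-yl]pent-2-en-1-ol | OC/C=C(\C)[C@@H](O[Si](C)(C)C(C)(C)C)C[C@H]1O[C@]1(C)CCC=C(C)C | intermediate
9 | (2E,4S)-1-bromo-4-[(tert-butyldimethylsilyl)oxy]-3-methyl-5-[(2R,3R)-3-methyl-3-(4-methylpent-3-en-1-yl)oxiran-2-yl]pent-2-ene | BrC/C=C(\C)[C@@H](O[Si](C)(C)C(C)(C)C)C[C@H]1O[C@]1(C)CCC=C(C)C | intermediate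
10 | methyl acetoacetate | COC(=O)CC(C)=O | starting material
11 | methyl (6E,8S)-8-[(tert-butyldimethylsilyl)oxy]-7-methyl-9-[(2R,3R)-3-methyl-3-(4-methylpent-3-en-1-yl)oxiran-2-yl]-3-oxonon-6-enoate | COC(=O)CC(=O)CC/C=C(\C)[C@@H](O[Si](C)(C)C(C)(C)C)C[C@H]1O[C@]1(C)CCC=C(C)C | intermediate
12 | methyl (2Z,6E,8S)-8-[(tert-butyldimethylsilyl)oxy]-3-[(diethoxyphosphoryl)oxy]-7-methyl-9-[(2R,3R)-3-methyl-3-(4-methylpent-3-en-1-yl)oxiran-2-yl]nona-2,6-dienoate | COC(=O)/C=C(\OP(=O)(OCC)OCC)CC/C=C(\C)[C@@H](O[Si](C)(C)C(C)(C)C)C[C@H]1O[C@]1(C)CCC=C(C)C | intermediate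
13 | (trimethylsilyl)methylmagnesium chloride | C[Si](C)(C)C[Mg]Cl | starting material
14 | methyl (2Z,6E,8S)-8-[(tert-butyldimethylsilyl)oxy]-7-methyl-9-[(2R,3R)-3-methyl-3-(4-methylpent-3-en-1-yl)oxiran-2-yl]-3-[(trimethylsilyl)methyl]nona-2,6-dienoate | COC(=O)/C=C(\C[Si](C)(C)C)CC/C=C(\C)[C@@H](O[Si](C)(C)C(C)(C)C)C[C@H]1O[C@]1(C)CCC=C(C)C | intermediate
15 | methyl (2Z,6E,8S,10R,11S)-8-[(tert-butyldimethylsilyl)oxy]-11-chloro-10-hydroxy-7,11,15-trimethyl-3-[(trimethylsilyl)methyl]hexadeca-2,6,14-trienoate | COC(=O)/C=C(\C[Si](C)(C)C)CC/C=C(\C)[C@@H](O[Si](C)(C)C(C)(C)C)C[C@@H](O)[C@@](C)(Cl)CCC=C(C)C | intermediate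
16 | 10-O-trifluoromethanesulfonate of 15 | COC(=O)/C=C(\C[Si](C)(C)C)CC/C=C(\C)[C@@H](O[Si](C)(C)C(C)(C)C)C[C@@H](OS(=O)(=O)C(F)(F)F)[C@@](C)(Cl)CCC=C(C)C | intermediate
17 | (S,S)-chloronium (chloriranium) ion bridging chain C10/C11 (target C3/C4), triflate salt | COC(=O)/C=C(\C[Si](C)(C)C)CC/C=C(\C)[C@@H](O[Si](C)(C)C(C)(C)C)C[C@@H]1[Cl+][C@@]1(C)CCC=C(C)C.[O-]S(=O)(=O)C(F)(F)F | intermediate
18 | methyl 1α-[(tert-butyldimethylsilyl)oxy]-3β-chloro-4β,10β-dimethyl-4α-(4-methylpent-3-en-1-yl)-8-methylene-trans-decalin-9β-carboxylate | CC(C)=CCC[C@]1(C)[C@@H](Cl)C[C@H](O[Si](C)(C)C(C)(C)C)[C@]2(C)[C@@H](C(=O)OC)C(=C)CC[C@@H]12 | intermediate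
19 | [1α-[(tert-butyldimethylsilyl)oxy]-3β-chloro-4β,10β-dimethyl-4α-(4-methylpent-3-en-1-yl)-8-methylene-trans-decalin-9β-yl]methanol | CC(C)=CCC[C@]1(C)[C@@H](Cl)C[C@H](O[Si](C)(C)C(C)(C)C)[C@]2(C)[C@@H](CO)C(=C)CC[C@@H]12 | intermediate
20 | 8α,12-epoxide of 19 (spiro-oxirane at C8, oxygen α) | CC(C)=CCC[C@]1(C)[C@@H](Cl)C[C@H](O[Si](C)(C)C(C)(C)C)[C@]2(C)[C@@H](CO)[C@@]3(CO3)CC[C@@H]12 | intermediate
21 | 1α-[(tert-butyldimethylsilyl)oxy]-3β-chloro-4β,10β-dimethyl-4α-(4-methylpent-3-en-1-yl)-trans-decal-7-ene-8,9β-dimethanol | CC(C)=CCC[C@]1(C)[C@@H](Cl)C[C@H](O[Si](C)(C)C(C)(C)C)[C@]2(C)[C@@H](CO)C(CO)=CC[C@@H]12 | intermediate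
22 | 1α-[(tert-butyldimethylsilyl)oxy]-3β-chloro-4β,10β-dimethyl-4α-(4-methylpent-3-en-1-yl)-trans-decal-7-ene-8,9β-dicarbaldehyde | CC(C)=CCC[C@]1(C)[C@@H](Cl)C[C@H](O[Si](C)(C)C(C)(C)C)[C@]2(C)[C@@H](C=O)C(C=O)=CC[C@@H]12 | intermediate
23 | (1S,3S,4S,5R,9R,10S)-3β-chloro-1α-hydroxy-4β,10β-dimethyl-4α-(4-methylpent-3-en-1-yl)-trans-decal-7-ene-8,9β-dicarbaldehyde (CNP0155449.1) | CC(C)=CCC[C@]1(C)[C@@H](Cl)C[C@H](O)[C@]2(C)[C@@H](C=O)C(C=O)=CC[C@@H]12 | target

Total step count: 16. Longest linear sequence: 16 steps (1 to 23).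

Steps most likely to fail

Step 11. The chloronium ion may be captured by the C1 silyl-ether oxygen (five-membered ether with loss of the silyl group) or may lose a proton, because the allylically oxygenated C5=C10 olefin is a weakened nucleophile. Ring B may also fail to close, or a hydride may shift from C1 to the C10 cation. The fallback changes the mode of ionisation from solvolysis of a triflate made in the flask in a protic fluoro alcohol to Lewis-acid ionisation of an isolable sulfonate in a non-polar medium. It sets out from 15, which is converted with MsCl/Et3N (CH2Cl2, 0 °C) into the β-chloro mesylate methyl (2Z,6E,8S,10R,11S)-8-[(tert-butyldimethylsilyl)oxy]-11-chloro-10-[(methylsulfonyl)oxy]-7,11,15-trimethyl-3-[(trimethylsilyl)methyl]hexadeca-2,6,14-trienoate (F1). F1 is ionised with Me2AlCl in CH2Cl2 at −78 to −20 °C, where a tight ion pair and the absence of solvent nucleophiles should favour the concerted chair–chair closure. The fallback comes back to the route at 18.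

Step 14. The elimination may remove the C9 instead of the C7 hydrogen (olefin in the wrong position), or a hydride shift may give the C12 aldehyde at 110 °C. The fallback replaces the aluminium-bound syn-elimination by a radical ring opening. It sets out from 20, which is treated with Cp2TiCl (trivalent titanium, made from Cp2TiCl2 and Mn in THF, rt). Homolysis of the epoxide gives the tertiary C8 radical, which is trapped by a second Cp2TiCl and loses a β-hydrogen from the less hindered C7, without base or heat. It comes back at 21 and makes no new compound (F0).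

Step 2. The vanadium peroxide may oxidise or cleave the α-hydroxy ketone faster than it epoxidises, chelation by the ketol may erode the 1,3-induction, and the free hydroxyl group may open the new epoxide at its tertiary carbon. The fallback postpones the epoxidation until the ketone has become an unreactive enoate. It sets out from 3, which is silylated (TBSCl, imidazole, DMF) to (3S,5E)-3-[(tert-butyldimethylsilyl)oxy]-6,10-dimethylundeca-5,9-dien-2-one (F2). F2 is olefinated with the sodium salt of 6 (NaH, THF) to ethyl (2E,4S,6E)-4-[(tert-butyldimethylsilyl)oxy]-3,7,11-trimethyldodeca-2,6,10-trienoate (F3). F3 is desilylated (Bu4NF, AcOH, THF) to the γ-hydroxy enoate ethyl (2E,4S,6E)-4-hydroxy-3,7,11-trimethyldodeca-2,6,10-trienoate (F4). F4 is epoxidised with VO(acac)2 and t-BuOOH in CH2Cl2, where the conjugated, electron-poor 2,3-olefin should stay untouched and the hydroxyl group should direct the reagent to the 6,7-olefin. This should give ethyl (2E,4S)-4-hydroxy-3-methyl-5-[(2R,3R)-3-methyl-3-(4-methylpent-3-en-1-yl)oxiran-2-yl]pent-2-enoate (F5). F5 is silylated (TBSCl, imidazole, DMF), which comes back to the route at 7.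

Further compounds
F1 | step 11 | methyl (2Z,6E,8S,10R,11S)-8-[(tert-butyldimethylsilyl)oxy]-11-chloro-10-[(methylsulfonyl)oxy]-7,11,15-trimethyl-3-[(trimethylsilyl)methyl]hexadeca-2,6,14-trienoate | COC(=O)/C=C(\C[Si](C)(C)C)CC/C=C(\C)[C@@H](O[Si](C)(C)C(C)(C)C)C[C@@H](OS(C)(=O)=O)[C@@](C)(Cl)CCC=C(C)C
F0 | step 14 | none | none
F2 | step 2 | (3S,5E)-3-[(tert-butyldimethylsilyl)oxy]-6,10-dimethylundeca-5,9-dien-2-one | CC(=O)[C@@H](O[Si](C)(C)C(C)(C)C)C/C=C(\C)CCC=C(C)C
F3 | step 2 | ethyl (2E,4S,6E)-4-[(tert-butyldimethylsilyl)oxy]-3,7,11-trimethyldodeca-2,6,10-trienoate | CCOC(=O)/C=C(\C)[C@@H](O[Si](C)(C)C(C)(C)C)C/C=C(\C)CCC=C(C)C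
F4 | step 2 | ethyl (2E,4S,6E)-4-hydroxy-3,7,11-trimethyldodeca-2,6,10-trienoate | CCOC(=O)/C=C(\C)[C@@H](O)C/C=C(\C)CCC=C(C)C
F5 | step 2 | ethyl (2E,4S)-4-hydroxy-3-methyl-5-[(2R,3R)-3-methyl-3-(4-methylpent-3-en-1-yl)oxiran-2-yl]pent-2-enoate | CCOC(=O)/C=C(\C)[C@@H](O)C[C@H]1O[C@]1(C)CCC=C(C)C
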